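**Plan**

1. Numbering: ring A is the seven-membered lactone (C1=C2, C3 carbonyl, ring O, C4 with two methyls, C5, C10); ring B is C5–C10; rings C and D are the bicyclo[3.3.1]nonane (ring C: C8, C9, C11, C12, C13, C14; ring D: C12–C17; C13 carries the exo-methylene, C14 the CO2Me, C16 the carbinol).
2. Cuts, last bond first: C16–OH; C8–C14 (ring C, cation–alkene closure); C11–C12 (dearomatising allylation of methyl 3,5-dimethylorsellinate, which brings all six ring D carbons); then rings A and B in one operation through C2–C3, C5–C10 and C8–C9.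
3. Enabling feature: C10 and C5 are linked through C1–C2–C3–O–C4. With C1 as a ketone this chain is a β-keto ester, so a Claisen acylation makes C2–C3 and the same chain then tethers a C9=C10 enal to a C5=C6–C7=C8 diene; ring A is the tether ring and ring B the cyclohexene of one intramolecular (4+2) cycloaddition.
4. Forward: sorbate-derived dienyl acyl-imidazole + enone acetal → rings A and B (step 4) → helpers removed (C6=C7 moved to C8=C9, C1 ketone turned into C1=C2, C11 aldehyde turned into an allylic carbonate) → ring D attached at C11 → ring C closed → C16 hydroxylated.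
5. Stereochemistry: C5/C10 (trans) and the absolute sense from the aminocatalysed endo cycloaddition; C12 from the chiral palladium catalyst; C9, C8 and C14 from the chair-like ring C closure steered by C10 and C12; C16 from exo-face attack on the diketone enolate.

Key step: step 4

Remark: 4, 5 (sold as an aqueous solution) and 14 are taken as purchasable; the catalyst enantiomer in step 4 is chosen from the usual shielding models.

**Step 1**
Reactants: 1 ethyl (2E,4E)-hexa-2,4-dienoate (ethyl sorbate)
Product: 2 (3E,5E)-2-methylhepta-3,5-dien-2-ol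
Conditions: MeMgBr (2.5 equiv), THF, 0 °C to rt; aq. NH4Cl
Reagents that add atoms: methylmagnesium bromide, C[Mg]Br
Why: Double 1,2-addition of the Grignard reagent to the ester (conjugate addition is negligible without copper) should give the tertiary dienol with both E alkenes intact; no stereocentre is formed.

**Step 2**
Reactants: 2 (3E,5E)-2-methylhepta-3,5-dien-2-ol
Product: 3 (3E,5E)-2-methylhepta-3,5-dien-2-yl 1H-imidazole-1-carboxylate
Conditions: n-BuLi (1.0 equiv), THF, −78 °C; CDI, −78 to 0 °C; used cold and at once
Reagents that add atoms: 1,1'-carbonyldiimidazole, O=C(n1ccnc1)n1ccnc1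
Why: Acyl transfer from CDI to the lithium alkoxide gives the imidazole carbamate under acid-free conditions, which the ionisable tertiary dienyl system needs.

**Step 3**
Reactants: 4 3-(triphenyl-λ5-phosphanylidene)butan-2-one; 5 2,2-dimethoxyacetaldehyde
Product: 6 (3E)-5,5-dimethoxy-3-methylpent-3-en-2-one
Conditions: CH2Cl2–H2O, 40 °C
Reagents that add atoms: none
Why: Wittig olefination with the α-methyl-stabilised ylide should give the E-trisubstituted enone (acetyl trans to the acetal carbon), as is usual for stabilised ylides.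

**Step 4**
Reactants: 6 (3E)-5,5-dimethoxy-3-methylpent-3-en-2-one; 3 (3E,5E)-2-methylhepta-3,5-dien-2-yl 1H-imidazole-1-carboxylate
Product: 9 (5aR,6R,7R,9aS)-1,1,5a,7-tetramethyl-3,5-dioxo-1,3,4,5,5a,6,7,9a-octahydro-2-benzoxepine-6-carbaldehyde (rings A and B; trans ring fusion; 5a-Me 6-CHO 7-Me all cis), via dienyl keto ester acetal 7 (not isolated), via dienyl keto ester enal 8 (not isolated)
Conditions: 6, LiN(SiMe3)2 (2.2 equiv), THF, −78 °C; 3 (1.1 equiv), −78 to 0 °C; AcOH (2.2 equiv); then MeCN–H2O, (2R,5R)-5-benzyl-2-tert-butyl-3-methylimidazolidin-4-one·CF3CO2H (20 mol %), −20 °C to rt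
Reagents that add atoms: water, O
Why: Proposed new method: the kinetic lithium enolate of 6 (C2, the acetyl methyl) attacks the carbamate carbon C3 of 3 and expels imidazolide (crossed Claisen acylation, closest known type: C-acylation of ketone enolates by alkyl imidazole-1-carboxylates), so that the new C2–C3 bond turns the chain C1–C2–C3–O–C4 into a tether between the C9=C10 alkene and the C5=C6–C7=C8 diene; after neutralisation the amine salt converts the allylic acetal into an α,β-unsaturated iminium ion, which lowers the LUMO of C9=C10 and triggers a concerted suprafacial (4+2) cycloaddition that forms C5–C10 and C8–C9 (closest known type: imidazolidinone-catalysed intramolecular Diels–Alder reaction of trienals, here asked to accept a β-acyl-β-methyl enal and an ester tether, which is the untested part). Ring B closes as the cyclohexene of the cycloaddition (six-membered, both new bonds) and ring A as its seven-membered tether ring (fused mode, tether on the dienophile carbon C10 and the diene terminus C5). C5 and C10 are controlled by the endo transition state of the iminium group, in which the tether carbonyl C1 (trans to the iminium carbon on the E alkene) is exo and the ring fusion therefore trans; C8 and C9 follow from the E,E-diene and E-dienophile geometry (8-Me, 9-CHO, 10-Me cis) and are erased again in step 5. The absolute sense is controlled by the benzyl group of the (2R,5R)-catalyst, which blocks one face of the E-iminium ion. The step needs carbon rather than oxygen acylation and deprotonation at C2 rather than at the acetal carbon (secured by the kinetic lithium enolate and the acyl-imidazole donor), a cycloaddition that runs only through the catalyst-bound ion (secured because acetal 7 is a poor dienophile until unmasked) and survival of the tertiary dienyl ester (secured by neutralisation, low temperature and the gem-dimethyl group at C4, which also favours the folded ester rotamer).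

**Step 5**
Reactants: 9 (5aR,6R,7R,9aS)-1,1,5a,7-tetramethyl-3,5-dioxo-1,3,4,5,5a,6,7,9a-octahydro-2-benzoxepine-6-carbaldehyde
Product: 10 (5aR,9aS)-1,1,5a,7-tetramethyl-3,5-dioxo-1,3,4,5,5a,8,9,9a-octahydro-2-benzoxepine-6-carbaldehyde (C8=C9 enal)
Conditions: RuHCl(CO)(PPh3)3 (5 mol %), toluene, 80 °C
Reagents that add atoms: none
Why: Ruthenium-hydride alkene migration (insertion/β-hydride elimination) can walk C6=C7 to C8=C9 along the α face, where the hydrogens on C8 and C9 lie syn, with the conjugated tetrasubstituted enal as thermodynamic sink; the C8 and C9 stereocentres vanish and C5 should be retained because any C5=C6 isomer re-forms C5–H on the same face.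

**Step 6**
Reactants: 10 (5aR,9aS)-1,1,5a,7-tetramethyl-3,5-dioxo-1,3,4,5,5a,8,9,9a-octahydro-2-benzoxepine-6-carbaldehyde
Product: 11 (5aR,9aS)-5-hydroxy-6-(hydroxymethyl)-1,1,5a,7-tetramethyl-4,5,5a,8,9,9a-hexahydro-2-benzoxepin-3(1H)-one (both epimers at the new carbinol C1)
Conditions: NaBH4, CeCl3·7H2O, MeOH, −40 to 0 °C
Reagents that add atoms: none
Why: Luche reduction should reduce the enal 1,2 to the allylic alcohol and the C1 ketone to the β-hydroxy lactone; the new C1 stereocentre is irrelevant because it is eliminated in step 7.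

**Step 7**
Reactants: 11 (5aR,9aS)-5-hydroxy-6-(hydroxymethyl)-1,1,5a,7-tetramethyl-4,5,5a,8,9,9a-hexahydro-2-benzoxepin-3(1H)-one
Product: 13 methyl [(5aR,9aS)-1,1,5a,7-tetramethyl-3-oxo-1,3,5a,8,9,9a-hexahydro-2-benzoxepin-6-yl]methyl carbonate, via bis(methyl carbonate) 12 (not isolated)
Conditions: ClCO2Me, pyridine, DMAP (cat.), CH2Cl2, 0 °C to rt; then DBU, rt
Reagents that add atoms: methyl chloroformate, COC(=O)Cl
Why: Acylation of both hydroxyls and E1cB elimination of the β-carbonate across C1–C2 gives the ring A enoate (cis by ring constraint), while the primary allylic carbonate at C11 survives as the leaving group for step 8.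

**Step 8**
Reactants: 13 methyl [(5aR,9aS)-1,1,5a,7-tetramethyl-3-oxo-1,3,5a,8,9,9a-hexahydro-2-benzoxepin-6-yl]methyl carbonate; 14 methyl 2,4-dihydroxy-3,5,6-trimethylbenzoate
Product: 15 methyl (3R)-6-hydroxy-2,3,5-trimethyl-4-oxo-3-{[(5aR,9aS)-1,1,5a,7-tetramethyl-3-oxo-1,3,5a,8,9,9a-hexahydro-2-benzoxepin-6-yl]methyl}cyclohexa-1,5-diene-1-carboxylate
Conditions: Pd2(dba)3·CHCl3 (2.5 mol %), N,N'-(trans-cyclohexane-1,2-diyl)bis[2-(diphenylphosphanyl)benzamide] (7.5 mol %, using the enantiomer that gives the (3R) product), CH2Cl2, rt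
Reagents that add atoms: none
Why: Tsuji–Trost allylic alkylation with dearomatisation: zerovalent palladium ionises the C11 carbonate to a π-allyl (C11–C9–C8), the released methoxide deprotonates 14, and the 4-oxido arene attacks the unhindered terminus C11 through its ring carbon C5 (the future C12, next to the 6-methyl carbon), the chiral ligand pocket choosing the face of the planar nucleophile and so the C12 configuration.

**Step 9**
Reactants: 15 methyl (3R)-6-hydroxy-2,3,5-trimethyl-4-oxo-3-{[(5aR,9aS)-1,1,5a,7-tetramethyl-3-oxo-1,3,5a,8,9,9a-hexahydro-2-benzoxepin-6-yl]methyl}cyclohexa-1,5-diene-1-carboxylate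
Product: 16 16-deoxy tetracycle (17 without the C16 hydroxyl; C16 epimers and enol in equilibrium)
Conditions: HN(SO2CF3)2 (10 mol %), CH2Cl2, −78 to −20 °C
Reagents that add atoms: none
Why: Protic-acid-initiated cation–alkene cyclisation: protonation of C8=C9 at C9 on the α face (anti to the axial C10 methyl) gives the tertiary C8 cation, which C14 of the C13=C14 bond captures through a chair-like six-membered transition state with C11 equatorial (trans B/C fusion, 8-methyl axial); the C12 centre forces the C15–C17 bridge onto the α face and so fixes C14, and loss of a proton from the C13 methyl gives the exo-methylene.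

**Step 10**
Reactants: 16 16-deoxy tetracycle
Product: 17 target natural product (the 16-hydroxy-15,17-diketone; hydroxyl exo and methyl endo at C16)
Conditions: DBU (1.1 equiv), 3-phenyl-2-(phenylsulfonyl)oxaziridine (1.2 equiv), THF, −40 °C to rt
Reagents that add atoms: 3-phenyl-2-(phenylsulfonyl)oxaziridine, O=S(=O)(c1ccccc1)N1OC1c1ccccc1
Why: Enolate hydroxylation of the 2-methyl-1,3-diketone by the N-sulfonyloxaziridine; the oxidant should reach C16 from the exo face (the face of ring D turned away from ring C) because ring C shields the endo face, which places the hydroxyl exo and the methyl endo as in the target.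

**Compound list**

1 | ethyl (2E,4E)-hexa-2,4-dienoate | CCOC(=O)/C=C/C=C/C | starting material
2 | (3E,5E)-2-methylhepta-3,5-dien-2-ol | C/C=C/C=C/C(C)(C)O | intermediate
3 | (3E,5E)-2-methylhepta-3,5-dien-2-yl 1H-imidazole-1-carboxylate | C/C=C/C=C/C(C)(C)OC(=O)n1ccnc1 | intermediate
4 | 3-(triphenyl-λ5-phosphanylidene)butan-2-one | CC(=O)C(C)=P(c1ccccc1)(c1ccccc1)c1ccccc1 | starting material
5 | 2,2-dimethoxyacetaldehyde | COC(OC)C=O | starting material
6 | (3E)-5,5-dimethoxy-3-methylpent-3-en-2-one | CC(=O)/C(C)=C/C(OC)OC | intermediate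
7 | (3E,5E)-2-methylhepta-3,5-dien-2-yl (4E)-6,6-dimethoxy-4-methyl-3-oxohex-4-enoate | C/C=C/C=C/C(C)(C)OC(=O)CC(=O)/C(C)=C/C(OC)OC | intermediate (not isolated)
8 | (3E,5E)-2-methylhepta-3,5-dien-2-yl (4E)-4-methyl-3,6-dioxohex-4-enoate | C/C=C/C=C/C(C)(C)OC(=O)CC(=O)/C(C)=C/C=O | intermediate (not isolated)
9 | (5aR,6R,7R,9aS)-1,1,5a,7-tetramethyl-3,5-dioxo-1,3,4,5,5a,6,7,9a-octahydro-2-benzoxepine-6-carbaldehyde | O=C[C@H]1[C@]2(C)C(=O)CC(=O)OC(C)(C)[C@H]2C=C[C@H]1C | intermediate
10 | (5aR,9aS)-1,1,5a,7-tetramethyl-3,5-dioxo-1,3,4,5,5a,8,9,9a-octahydro-2-benzoxepine-6-carbaldehyde | O=CC=1[C@]2(C)C(=O)CC(=O)OC(C)(C)[C@H]2CCC=1C | intermediate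
11 | (5aR,9aS)-5-hydroxy-6-(hydroxymethyl)-1,1,5a,7-tetramethyl-4,5,5a,8,9,9a-hexahydro-2-benzoxepin-3(1H)-one (carbinol epimers) | OCC=1[C@]2(C)C(O)CC(=O)OC(C)(C)[C@H]2CCC=1C | intermediate
12 | bis(methyl carbonate) of 11 | COC(=O)OCC=1[C@]2(C)C(OC(=O)OC)CC(=O)OC(C)(C)[C@H]2CCC=1C | intermediate (not isolated)
13 | methyl [(5aR,9aS)-1,1,5a,7-tetramethyl-3-oxo-1,3,5a,8,9,9a-hexahydro-2-benzoxepin-6-yl]methyl carbonate | COC(=O)OCC=1[C@]2(C)C=CC(=O)OC(C)(C)[C@H]2CCC=1C | intermediate
14 | methyl 2,4-dihydroxy-3,5,6-trimethylbenzoate | COC(=O)c1c(C)c(C)c(O)c(C)c1O | starting material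
15 | methyl (3R)-6-hydroxy-2,3,5-trimethyl-4-oxo-3-{[(5aR,9aS)-1,1,5a,7-tetramethyl-3-oxo-1,3,5a,8,9,9a-hexahydro-2-benzoxepin-6-yl]methyl}cyclohexa-1,5-diene-1-carboxylate | COC(=O)C1=C(C)[C@@](C)(CC=2[C@]3(C)C=CC(=O)OC(C)(C)[C@H]3CCC=2C)C(=O)C(C)=C1O | intermediate
16 | 16-deoxy tetracycle: ring A 1-en-3-one lactone with 4,4-dimethyl; 5-H α, 10-methyl β, 9-H α, 8-methyl β; rings C and D a bicyclo[3.3.1]nonane with 12-methyl, 13-methylidene, 14-methoxycarbonyl and 15,17-dioxo groups, the C15–C17 bridge on the α face of ring C; 16-methyl without hydroxyl (C16 epimers) | C=C1[C@@]2(C)C[C@H]3[C@]4(C)C=CC(=O)OC(C)(C)[C@H]4CC[C@]3(C)[C@]1(C(=O)OC)C(=O)C(C)C2=O | intermediate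
17 | target natural product: the tetracycle of 16 with a hydroxyl at C16, the hydroxyl exo (turned away from ring C) and the 16-methyl endo | C=C1[C@@]2(C)C[C@H]3[C@]4(C)C=CC(=O)OC(C)(C)[C@H]4CC[C@]3(C)[C@]1(C(=O)OC)C(=O)[C@@](C)(O)C2=O | target

**Count and risks**

Total steps: 10. Longest linear sequence: 9 steps (1 → 2 → 3 → 9 → 10 → 11 → 13 → 15 → 16 → 17).

Steps most likely to fail:

1. Step 4. The cycloaddition stage may be outrun by ionisation of the tertiary dienyl ester in the weakly acidic aminocatalytic medium, or the hindered β,β-disubstituted iminium ion may react slowly and with poor face or endo/exo control. Fallback with known reactions, from 6 and 3, returning at 9: run the crossed Claisen acylation alone and isolate 7; unmask the acetal with pyridinium p-toluenesulfonate in wet acetone and isolate 8; warm 8 in toluene (40–60 °C) for an uncatalysed thermal intramolecular Diels–Alder reaction of the doubly activated ene-dicarbonyl dienophile. This gives racemic material, 9 together with the mirror-image cycloadduct F1, and the two are separated by chromatography on a chiral stationary phase.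

2. Step 8. Allylation may go to oxygen or to the ring carbon between the two oxygens instead of the carbon next to the 6-methyl group, and the ligand may control the new quaternary centre poorly. Fallback from 13, returning at 15: methanolysis of the carbonate (K2CO3, MeOH, 0 °C) gives allylic alcohol F2, and CBr4/PPh3 gives allylic bromide F3. The lithium phenolate of 14 (LiN(SiMe3)2, toluene, 0 °C) is then alkylated with F3 as a contact ion pair in the non-polar medium, which favours carbon over oxygen. The product 15 is separated from the C12 epimer of 15 F4.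

3. Step 9. The C8 cation may be trapped by the enol oxygen (cyclic enol ether) instead of C14, or the acid may cleave the tertiary C4–O bond of the lactone. Fallback from 15, returning at 16: O-methylation of the vinylogous acid with Me3SiCHN2 (toluene–MeOH) gives methyl enol ether F5, so that only carbon can trap the cation irreversibly. The same catalytic HN(SO2CF3)2 closure then gives the cyclised methyl enol ether F6, and dilute HCl in THF hydrolyses the vinylogous ester to 16.

**Further compounds**

F1 | step 4 | (5aS,6S,7S,9aR)-1,1,5a,7-tetramethyl-3,5-dioxo-1,3,4,5,5a,6,7,9a-octahydro-2-benzoxepine-6-carbaldehyde (mirror image of 9) | O=C[C@@H]1[C@@]2(C)C(=O)CC(=O)OC(C)(C)[C@@H]2C=C[C@@H]1C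
F2 | step 8 | (5aR,9aS)-6-(hydroxymethyl)-1,1,5a,7-tetramethyl-5a,8,9,9a-tetrahydro-2-benzoxepin-3(1H)-one | OCC=1[C@]2(C)C=CC(=O)OC(C)(C)[C@H]2CCC=1C
F3 | step 8 | (5aR,9aS)-6-(bromomethyl)-1,1,5a,7-tetramethyl-5a,8,9,9a-tetrahydro-2-benzoxepin-3(1H)-one | BrCC=1[C@]2(C)C=CC(=O)OC(C)(C)[C@H]2CCC=1C
F4 | step 8 | (3S) epimer of 15 (C12 epimer) | COC(=O)C1=C(C)[C@](C)(CC=2[C@]3(C)C=CC(=O)OC(C)(C)[C@H]3CCC=2C)C(=O)C(C)=C1O
F5 | step 9 | O-methyl enol ether of 15 (6-methoxy in place of 6-hydroxy) | COC(=O)C1=C(C)[C@@](C)(CC=2[C@]3(C)C=CC(=O)OC(C)(C)[C@H]3CCC=2C)C(=O)C(C)=C1OC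
F6 | step 9 | C15 methyl enol ether of 16 | C=C1[C@@]2(C)C[C@H]3[C@]4(C)C=CC(=O)OC(C)(C)[C@H]4CC[C@]3(C)[C@]1(C(=O)OC)C(OC)=C(C)C2=O
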